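## Analysis of the target

The target (29) is a germacranolide of the melampolide type. Germacrane numbering is used throughout: ring carbons C1–C10, lactone carbons C11–C13 (C12 the carbonyl, C13 the methylene), C14 the methyl on C10 and C15 the methyl on C4. The ten-membered carbocycle carries a 1(10)Z and a 4E trisubstituted alkene and is fused through C6–C7 to an α-methylene-γ-butyrolactone whose oxygen sits on C6. Four contiguous ring stereocentres are present, C6 (S), C7 (R), C8 (R) and C9 (R). H6 and H7 are trans (trans-fused lactone), C11 on C7 and the oxygen on C8 lie on the same face of the ring, and the oxygens on C8 and C9 are trans. O8 carries a (2R,3R)-2,3-dimethyloxirane-2-carbonyl (epoxyangeloyl) group with two further stereocentres, and O9 an acetyl group. The sensitive parts are the exocyclic enoate (an acceptor for amines, thiols and alkoxides), the epoxy ester, the two neighbouring esters (which can exchange places once one hydroxyl is free under base), the allylic C6–O bond, and the cyclodeca-1,5-diene (Cope rearrangement on heating, transannular cyclisation in acid). The difficulty is a medium ring with two trisubstituted alkenes of opposite geometry beside four consecutive stereocentres, plus two adjacent oxygens that must end up with different acyl groups. The strategy rests on the lactone: its oxygen is on C6, allylic to C4=C5, and C11 is on C7. This is the pattern left when a carboxymethyl radical adds to C7 of a C4=C5–C6=C7 diene and the carboxyl group captures the allyl cation at C6, with the neighbouring C8 stereocentre directing the addition.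

## Retrosynthetic reasoning

**C8 ester.** The O8–acyl bond of 29 is cut first, giving alcohol 23 and acid 27 (activated as mixed anhydride 28). The epoxy ester is the most fragile part and 27 is an independent chiral fragment, so it is attached last, at room temperature, after the ring exists. The forward reaction has to acylate a hindered secondary alcohol without moving the neighbouring acetate and without heating the 1,5-diene.

**O9 acetate and O8 silyl ether.** 23 comes from silyl ether 22, and 22 from alcohol 21. The two oxygens are distinguished by their origin: O8 is bought with the chiral pool and is silylated from 10 onwards, whereas O9 is created as a free hydroxyl in the ring closure and is acetylated at once. No selective acylation of a diol is ever needed.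

**C9–C10 bond (ring closure).** 21 is opened between the carbinol carbon C9 and the alkene carbon C10, giving iodoalkene aldehyde 20. This cut puts the Z geometry of C1=C10 into an acyclic iodoalkene made earlier (6), creates O9 in the same event, and keeps the ring-forming bond away from the crowded C6–C7 region. Closing at one of the alkenes would leave the geometry of a trisubstituted double bond to the ring closure. The forward reaction must close a ten-membered ring, retain the Z alkene and set C9 trans to O8.

**C9 oxidation level.** 20 comes from primary alcohol 19 and this from bis-silyl ether 18. O9 carries a triisopropylsilyl group and O8 a tert-butyldiphenylsilyl group. An ester on O9 was not used, because it would be lost in the hydrolysis leading to 16 and the freed hydroxyl could lactonise onto the malonic acid or add to the enoate. The silyl pair survives warm acid and hydroxide, and the primary ether can be removed beside the secondary one.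

**C11=C13.** The methylene of 18 is traced to the carboxyl group of acid 16 (through Mannich base 17), and 16 to methyl ester 14 (through the opened salt 15). The extra carboxyl at C11 is what the annulation leaves behind. It is used for a decarboxylative one-carbon methylenation, so no strong-base enolate chemistry is needed on the lactone.

**C7–C11 and C6–O (key disconnection).** Lactone 14 is cut at both bonds to triene 12 and malonate 13. This removes the lactone ring, two skeletal bonds and the stereocentres C6 and C7 (plus the transient C11) in one step, and leaves an acyclic E,E-diene whose only stereocentre is C8. The forward reaction is an oxidative radical annulation mediated by trivalent manganese. It must add the radical at C7 and not at C4 or at the iodoalkene, choose the face of C7 anti to the C8–O bond, and close the lactone at C6 trans to the C8 branch.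

**C6=C7.** 12 is cut at the diene double bond C6=C7 into allylic phosphonate 6 and aldehyde 11. The 4E alkene and the Z iodoalkene are both already present in 6, so the olefination only has to deliver one E disubstituted double bond.

**Phosphonate 6.** 6 comes from aldehyde 5 by an iodo-olefination that sets the Z geometry. 5 comes from geranyl bromide 1 through phosphonate 2, epoxide 3 and diol 4. The E C4=C5 alkene and C15 are bought with 1, and the terminal prenyl alkene is the masked C1 aldehyde.

**Aldehyde 11.** 11 comes from ester 10, which is built from glycerate acetonide 7 through diol 8 and monosilyl ether 9. The stereocentre of 7 becomes C8, its ester carbon becomes C7 and its CH2O carbon becomes C9. The protecting groups are exchanged on this small fragment, before the convergent step.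

**Acid 27.** 27 comes from epoxy alcohol 26, this from allylic alcohol 25, and this from angelic acid 24. The Z alkene of 24 fixes the cis relation of the C3 methyl and the carboxyl, and a reagent-controlled epoxidation sets the absolute configuration.

## Alternatives that were turned down

**Alternative 1:** The disconnection is at C5–C6 and C4–C15 together with the lactone acyl–oxygen bond. In the forward sense a zerovalent nickel catalyst joins a terminal C4≡C5 alkyne and a C6 aldehyde in an open-chain precursor, a methylzinc reagent methylates C4, and the zinc alkoxide closes onto the C12 ester to give the acetonide lactone A1.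
- For it: ring, 4E alkene, C15 and lactone arise in one operation, and the syn carbometalation guarantees the geometry at C4=C5. On this point it is stronger than the chosen route, which relies on the geranyl geometry surviving an allylic phosphonate anion.
- Against it: C6 would be created during a ten-membered closure with only C7 to control it. The aldehyde is α-branched at C7 with a β-oxygen on C8, so epimerisation and elimination threaten before cyclisation. Medium-ring closure through an oxanickelacycle competes with simple reductive coupling and oligomerisation. The precursor must already contain the C7–C8–C9 triad and the Z C1=C10 alkene on C9, all made acyclically.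
- A1 still lacks C13 and has O8 and O9 tied together, so strong-base methylenation and a regioselective acylation of a trans-diol remain.
- In its place the chosen strategy sets C6 and C7 on an acyclic substrate from one stereocentre, keeps O8 and O9 distinct from the start, and obtains C13 from the carboxyl that the annulation leaves.

**Alternative 2:** The ten-membered diene is traced back to a tricyclic cyclobutane made by enone–cyclobutene photocycloaddition on a chiral-pool cyclohexenone. The σ-bonds C1–C4 and C5–C10 of that adduct are broken by flash thermolysis to unveil C1=C10 and C4=C5 in dienone A2.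
- For it: no macrocyclisation is needed, which is a real advantage over the high-dilution ring closure of the chosen route. C7 comes from the chiral pool, and the cycloreversion is known to favour a Z,E-1,5-diene, which fits the target.
- Against it: the photoaddition must join two fully substituted carbons (C10 and C4, each bearing a methyl) with the correct orientation of the methylcyclobutene. The enone must already carry oxygen at C6 and C8, which costs several substrate-controlled steps. The cyclodecadiene is formed at a temperature where Cope rearrangement to the divinylcyclohexane competes.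
- From A2 the C9 ketone still has to be reduced with the right sense, and C12 oxidised and lactonised. C6, C8 and C9 are each set in a separate step, and the count is at least as long as the chosen route.
- The chosen strategy gives up the entropic advantage but builds both alkene geometries in acyclic, predictable steps and sets C6 and C7 together.

**Alternative 3:** The ring is cut at C8–C9. Low-valent titanium couples a C8 aldehyde and a C9 enal of a lactone dialdehyde to the diol lactone A3, forming the ring and both carbinol centres.
- For it: the most convergent endgame of all. The ring and two stereocentres are made in one step from two aldehydes, and medium-ring pinacol closures tend to give the trans-diol that is needed. On step count after the lactone it is stronger than the chosen route.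
- Against it: two new centres are formed with no handle on their relation to C7. The C8 aldehyde is β to the lactone oxygen on C6 and α to C7, so elimination and epimerisation are likely. Low-valent titanium can cleave the allylic C6–O bond, couple the enal through its γ-carbon, or deoxygenate the diol.
- A3 is again an undifferentiated diol without C13.
- The chosen strategy buys C8 with its oxygen already protected and forms only C9 in the ring closure, so one uncertain centre replaces two.

Key step: step 10

Remark: C11 of 14 and 16 is drawn as the trans epimer. The centre is acidic and is destroyed in step 12, so its configuration has no consequence. The epoxide and diol carbons of 3 and 4 are racemic and vanish in step 3.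

## Route

Step 1
Reactants: 1 geranyl bromide
Product: 2 diethyl [(2E)-3,7-dimethylocta-2,6-dien-1-yl]phosphonate
Conditions: P(OEt)3 (neat), 120 °C, EtBr distilled off
Reagents that add atoms: triethyl phosphite, CCOP(OCC)OCC
Why: Michaelis–Arbuzov reaction of a primary allylic bromide; SN2 attack of phosphorus at C1 keeps the 2E alkene, and distillation of 2 removes all trivalent phosphorus before the peracid step.

Step 2
Reactants: 2 diethyl [(2E)-3,7-dimethylocta-2,6-dien-1-yl]phosphonate
Product: 3 diethyl [(2E)-5-(3,3-dimethyloxiran-2-yl)-3-methylpent-2-en-1-yl]phosphonate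
Conditions: mCPBA (1.0 equiv), NaHCO3, CH2Cl2, 0 °C
Reagents that add atoms: 3-chloroperbenzoic acid, OOC(=O)c1cccc(Cl)c1
Why: Prilezhaev epoxidation; the peracid takes the remote, more electron-rich 6,7-alkene and leaves the 2,3-alkene, which is deactivated by the phosphonylmethyl group.

Step 3
Reactants: 3 diethyl [(2E)-5-(3,3-dimethyloxiran-2-yl)-3-methylpent-2-en-1-yl]phosphonate
Product: 5 diethyl [(2E)-3-methyl-6-oxohex-2-en-1-yl]phosphonate, via 6,7-diol 4 (not isolated)
Conditions: H5IO6, THF/H2O, 0 °C → rt
Reagents that add atoms: none
Why: Acid opens the epoxide with water at the tertiary carbon to diol 4, which periodate cleaves (Malaprade cleavage); the aldehyde oxygen is the former epoxide oxygen, and the phosphonate and the 2E alkene are inert.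

Step 4
Reactants: 5 diethyl [(2E)-3-methyl-6-oxohex-2-en-1-yl]phosphonate
Product: 6 diethyl [(2E,6Z)-7-iodo-3-methylocta-2,6-dien-1-yl]phosphonate
Conditions: EtPPh3Br, n-BuLi, THF, rt; I2, −78 °C; NaN(SiMe3)2, −20 °C; then 5, −78 → −20 °C
Reagents that add atoms: ethyltriphenylphosphonium bromide, CC[P+](c1ccccc1)(c1ccccc1)c1ccccc1.[Br-]; iodine, II
Why: Stork–Zhao-type iodo-olefination with the α-methyl α-iodo ylide made in the flask; the non-stabilised ylide reacts under kinetic control to put iodine cis to the chain (Z), and it is not basic enough to deprotonate the phosphonate CH2.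

Step 5
Reactants: 7 methyl (S)-2,2-dimethyl-1,3-dioxolane-4-carboxylate
Product: 8 methyl (S)-2,3-dihydroxypropanoate
Conditions: Dowex 50W (H+ form), MeOH, rt
Reagents that add atoms: none
Why: Acid-catalysed transacetalisation to methanol frees the diol without touching the ester or the stereocentre.

Step 6
Reactants: 8 methyl (S)-2,3-dihydroxypropanoate
Product: 9 methyl (S)-2-hydroxy-3-(triisopropylsilyloxy)propanoate
Conditions: iPr3SiCl (1.05 equiv), imidazole, CH2Cl2, 0 °C
Reagents that add atoms: chlorotriisopropylsilane, CC(C)[Si](Cl)(C(C)C)C(C)C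
Why: Silylation with a bulky chlorosilane is selective for the primary hydroxyl over the hindered, electron-poor α-hydroxy ester position.

Step 7
Reactants: 9 methyl (S)-2-hydroxy-3-(triisopropylsilyloxy)propanoate
Product: 10 methyl (S)-2-(tert-butyldiphenylsilyloxy)-3-(triisopropylsilyloxy)propanoate
Conditions: tBuPh2SiCl, imidazole, DMAP (cat.), DMF, 40 °C
Reagents that add atoms: tert-butylchlorodiphenylsilane, CC(C)(C)[Si](Cl)(c1ccccc1)c1ccccc1
Why: Silylation of the secondary hydroxyl under nucleophilic catalysis; this ether is chosen because it survives warm AcOH, hydroxide and the later selective fluoride step, and the stereocentre is not involved.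

Step 8
Reactants: 10 methyl (S)-2-(tert-butyldiphenylsilyloxy)-3-(triisopropylsilyloxy)propanoate
Product: 11 (S)-2-(tert-butyldiphenylsilyloxy)-3-(triisopropylsilyloxy)propanal
Conditions: iBu2AlH, CH2Cl2, −78 °C; aq. potassium sodium tartrate
Reagents that add atoms: none
Why: Partial reduction of an α-oxygenated ester; the aluminium hemiacetal is stable at −78 °C and releases the aldehyde only on work-up, and 11 is used without chromatography to avoid epimerisation.

Step 9
Reactants: 6 diethyl [(2E,6Z)-7-iodo-3-methylocta-2,6-dien-1-yl]phosphonate; 11 (S)-2-(tert-butyldiphenylsilyloxy)-3-(triisopropylsilyloxy)propanal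
Product: 12 (2R,3E,5E,9Z)-2-(tert-butyldiphenylsilyloxy)-10-iodo-6-methyl-1-(triisopropylsilyloxy)undeca-3,5,9-triene
Conditions: LiN(iPr)2 (1.05 equiv), THF, −78 °C; then 11, DMPU, −78 °C → rt
Reagents that add atoms: none
Why: Horner–Wadsworth–Emmons olefination of an allylic phosphonate; the amide base deprotonates P–CH2 without halogen–metal exchange, the anion attacks through its α-carbon (the γ-carbon is fully substituted), and elimination on warming gives the E C6=C7 bond while the cold α-silyloxy aldehyde keeps its configuration (C8 becomes R only by a change of priorities).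

Step 10
Reactants: 12 (2R,3E,5E,9Z)-2-(tert-butyldiphenylsilyloxy)-10-iodo-6-methyl-1-(triisopropylsilyloxy)undeca-3,5,9-triene; 13 potassium methyl malonate
Product: 14 methyl (3S,4R,5S)-4-[(1R)-1-(tert-butyldiphenylsilyloxy)-2-(triisopropylsilyloxy)ethyl]-5-[(1E,5Z)-6-iodo-2-methylhepta-1,5-dien-1-yl]-2-oxooxolane-3-carboxylate
Conditions: Mn(OAc)3·2H2O (2.2 equiv), Cu(OAc)2 (0.2 equiv), 13 (3 equiv), degassed AcOH, 50 °C, N2
Reagents that add atoms: none
Why: This is an oxidative radical (3+2) lactone annulation, the manganese triacetate carbolactonisation long used on alkenes and 1,3-dienes with malonic half-esters. The malonate carboxylate binds trivalent manganese, and enolisation with inner-sphere electron transfer releases the electrophilic radical •CH(CO2Me)CO2H; it adds to C7 because only this terminus leaves an allyl radical spread over C6 to C4 with a tertiary end, whereas C4 is fully substituted and the isolated, inductively deactivated iodoalkene is far less reactive than the diene. Divalent copper (turned over by Mn(OAc)3) or trivalent manganese oxidises the allyl radical, and the tethered carboxylic acid captures the cation at C6 in a 5-exo closure; capture at C4 would need a seven-membered ring, so the γ-lactone is the only ring formed and C4=C5 returns with E geometry from the s-trans diene. C7 is controlled by C8: with C8–H in the diene plane the radical enters anti to the C8–O bond, away from the tert-butyldiphenylsilyloxy group, and the inside-alkoxy picture for electrophilic reagents leads to the same 7R,8R product. C6 is controlled by C7: the cation rotates about C6–C7 before closure and the ring forms with the C5 alkenyl group and the C8 branch trans (6S), which avoids their eclipsing. C11 is acidic, settles trans to the C8 branch and is removed in step 12. The step needs regioselectivity, facial selectivity at C7 and protecting groups that survive warm AcOH; the substitution pattern of the diene, the C8 stereocentre and the two robust silyl ethers are expected to provide them.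

Step 11
Reactants: 14 methyl (3S,4R,5S)-4-[(1R)-1-(tert-butyldiphenylsilyloxy)-2-(triisopropylsilyloxy)ethyl]-5-[(1E,5Z)-6-iodo-2-methylhepta-1,5-dien-1-yl]-2-oxooxolane-3-carboxylate
Product: 16 (3S,4R,5S)-4-[(1R)-1-(tert-butyldiphenylsilyloxy)-2-(triisopropylsilyloxy)ethyl]-5-[(1E,5Z)-6-iodo-2-methylhepta-1,5-dien-1-yl]-2-oxooxolane-3-carboxylic acid, via dilithium hydroxy malonate 15 (not isolated)
Conditions: LiOH, THF/H2O, 0 °C → rt; then 1 M HCl to pH 3, 0 °C
Reagents that add atoms: lithium hydroxide, [Li+].[OH-]
Why: Saponification; hydroxide cleaves the methyl ester and opens the lactone to salt 15, and at pH 3 the γ-hydroxy malonic acid closes again to the five-membered lactone, the only ring available because O8 and O9 are silylated; C6 and C7 have no retro-aldol or elimination path.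

Step 12
Reactants: 16 (3S,4R,5S)-4-[(1R)-1-(tert-butyldiphenylsilyloxy)-2-(triisopropylsilyloxy)ethyl]-5-[(1E,5Z)-6-iodo-2-methylhepta-1,5-dien-1-yl]-2-oxooxolane-3-carboxylic acid
Product: 18 (4R,5S)-4-[(1R)-1-(tert-butyldiphenylsilyloxy)-2-(triisopropylsilyloxy)ethyl]-5-[(1E,5Z)-6-iodo-2-methylhepta-1,5-dien-1-yl]-3-methylideneoxolan-2-one, via Mannich base 17 (not isolated)
Conditions: Et2NH, 37% aq. HCHO, THF, rt; then NaOAc, AcOH, 60 °C
Reagents that add atoms: formaldehyde, C=O
Why: Decarboxylative Mannich methylenation, the classical route from α-carboxy lactones to α-methylene lactones; C11 is aminomethylated to 17, and warming in buffered AcOH expels CO2 and Et2NH in one fragmentation, which also removes the C11 stereocentre.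

Step 13
Reactants: 18 (4R,5S)-4-[(1R)-1-(tert-butyldiphenylsilyloxy)-2-(triisopropylsilyloxy)ethyl]-5-[(1E,5Z)-6-iodo-2-methylhepta-1,5-dien-1-yl]-3-methylideneoxolan-2-one
Product: 19 (4R,5S)-4-[(1R)-1-(tert-butyldiphenylsilyloxy)-2-hydroxyethyl]-5-[(1E,5Z)-6-iodo-2-methylhepta-1,5-dien-1-yl]-3-methylideneoxolan-2-one
Conditions: HF·pyridine, pyridine, THF, 0 °C → rt
Reagents that add atoms: none
Why: Selective desilylation; under buffered acidic fluoride the primary triisopropylsilyl ether is cleaved well before the secondary, doubly flanked tert-butyldiphenylsilyl ether, and the medium does not add to the enoate.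

Step 14
Reactants: 19 (4R,5S)-4-[(1R)-1-(tert-butyldiphenylsilyloxy)-2-hydroxyethyl]-5-[(1E,5Z)-6-iodo-2-methylhepta-1,5-dien-1-yl]-3-methylideneoxolan-2-one
Product: 20 (2R)-2-(tert-butyldiphenylsilyloxy)-2-{(2S,3R)-2-[(1E,5Z)-6-iodo-2-methylhepta-1,5-dien-1-yl]-4-methylidene-5-oxooxolan-3-yl}acetaldehyde
Conditions: Dess–Martin periodinane, CH2Cl2, 0 °C → rt
Reagents that add atoms: none
Why: Dess–Martin oxidation is neutral and does not epimerise the α-silyloxy aldehyde, which is carried on crude.

Step 15
Reactants: 20 (2R)-2-(tert-butyldiphenylsilyloxy)-2-{(2S,3R)-2-[(1E,5Z)-6-iodo-2-methylhepta-1,5-dien-1-yl]-4-methylidene-5-oxooxolan-3-yl}acetaldehyde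
Product: 21 (1(10)Z,4E,6S,7R,8R,9R)-8-(tert-butyldiphenylsilyloxy)-9-hydroxygermacra-1(10),4,11(13)-trien-12,6-olide
Conditions: CrCl2 (10 equiv), NiCl2 (0.1 equiv), degassed DMSO, slow addition of 20 to 0.002 M, rt
Reagents that add atoms: none
Why: Intramolecular Nozaki–Hiyama–Kishi reaction; zerovalent nickel inserts into the C–I bond with retention of the Z geometry, transmetallation gives an alkenylchromium species that adds only to the aldehyde (lactone and enoate are tolerated), and high dilution favours the ten-membered ring; C9 should form R because the closure that keeps both the C8 silyloxy group and the chromium-bound carbonyl oxygen on the outside of the forming ring places them trans.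

Step 16
Reactants: 21 (1(10)Z,4E,6S,7R,8R,9R)-8-(tert-butyldiphenylsilyloxy)-9-hydroxygermacra-1(10),4,11(13)-trien-12,6-olide
Product: 22 (1(10)Z,4E,6S,7R,8R,9R)-9-acetoxy-8-(tert-butyldiphenylsilyloxy)germacra-1(10),4,11(13)-trien-12,6-olide
Conditions: Ac2O, DMAP (cat.), pyridine, CH2Cl2, 0 °C → rt
Reagents that add atoms: acetic anhydride, CC(=O)OC(C)=O
Why: DMAP-catalysed acetylation of the only free hydroxyl; O8 is still silylated, so no regiochemical question arises.

Step 17
Reactants: 22 (1(10)Z,4E,6S,7R,8R,9R)-9-acetoxy-8-(tert-butyldiphenylsilyloxy)germacra-1(10),4,11(13)-trien-12,6-olide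
Product: 23 (1(10)Z,4E,6S,7S,8R,9R)-9-acetoxy-8-hydroxygermacra-1(10),4,11(13)-trien-12,6-olide
Conditions: Bu4NF, AcOH (1:1), THF, rt
Reagents that add atoms: none
Why: Fluoride cleavage of the silyl ether; the AcOH buffer keeps the medium near neutral, so the acetate should not migrate from O9 to O8 and nothing adds to the enoate (the C7 descriptor changes to S only through priorities).

Step 18
Reactants: 24 angelic acid [(Z)-2-methylbut-2-enoic acid]
Product: 25 (Z)-2-methylbut-2-en-1-ol
Conditions: LiAlH4, Et2O, 0 °C
Reagents that add atoms: none
Why: Hydride reduction of the acid to the allylic alcohol at low temperature, without conjugate reduction or Z to E isomerisation.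

Step 19
Reactants: 25 (Z)-2-methylbut-2-en-1-ol
Product: 26 [(2S,3R)-2,3-dimethyloxiran-2-yl]methanol
Conditions: Ti(OiPr)4 (0.1 equiv), L-(+)-diethyl tartrate (0.12 equiv), tBuOOH, 4 Å sieves, CH2Cl2, −20 °C
Reagents that add atoms: tert-butyl hydroperoxide, CC(C)(C)OO
Why: Sharpless asymmetric epoxidation; L-(+)-tartrate delivers oxygen to the face that gives 2S, the same sense as in the epoxidation of nerol to its (2S,3R)-epoxide, and the Z alkene then fixes C3 as R with the C3 methyl cis to CH2OH.

Step 20
Reactants: 26 [(2S,3R)-2,3-dimethyloxiran-2-yl]methanol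
Product: 27 (2R,3R)-2,3-dimethyloxirane-2-carboxylic acid
Conditions: RuCl3 (cat.), NaIO4, CCl4/MeCN/H2O, rt
Reagents that add atoms: sodium periodate, [Na+].[O-]I(=O)(=O)=O; water, O
Why: RuO4-catalysed oxidation of a primary epoxy alcohol to the glycidic acid leaves the epoxide intact; C2 becomes R only because CO2H now outranks C3.

Step 21
Reactants: 27 (2R,3R)-2,3-dimethyloxirane-2-carboxylic acid; 23 (1(10)Z,4E,6S,7S,8R,9R)-9-acetoxy-8-hydroxygermacra-1(10),4,11(13)-trien-12,6-olide
Product: 29 (1(10)Z,4E,6S,7R,8R,9R)-9-acetoxy-8-[(2R,3R)-2,3-dimethyloxirane-2-carbonyloxy]germacra-1(10),4,11(13)-trien-12,6-olide (CNP0304643.4), via mixed anhydride 28 (not isolated)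
Conditions: 2,4,6-trichlorobenzoyl chloride, Et3N, THF, rt; then 23, DMAP, toluene, rt
Reagents that add atoms: none
Why: Yamaguchi esterification; acid 27 is converted to mixed anhydride 28 and DMAP transfers the epoxyacyl group to the hindered C8 hydroxyl at room temperature, so no stereocentre is touched and the 1,5-diene is never heated.

## Compound list

1 | geranyl bromide, (2E)-1-bromo-3,7-dimethylocta-2,6-diene | CC(C)=CCC/C(C)=C/CBr | starting material
2 | diethyl [(2E)-3,7-dimethylocta-2,6-dien-1-yl]phosphonate | CC(C)=CCC/C(C)=C/CP(=O)(OCC)OCC | intermediate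
3 | diethyl [(2E)-5-(3,3-dimethyloxiran-2-yl)-3-methylpent-2-en-1-yl]phosphonate (racemic at the oxirane carbon) | CC1(C)OC1CC/C(C)=C/CP(=O)(OCC)OCC | intermediate
4 | diethyl [(2E)-6,7-dihydroxy-3,7-dimethyloct-2-en-1-yl]phosphonate (racemic) | CC(C)(O)C(O)CC/C(C)=C/CP(=O)(OCC)OCC | intermediate (not isolated)
5 | diethyl [(2E)-3-methyl-6-oxohex-2-en-1-yl]phosphonate | O=CCC/C(C)=C/CP(=O)(OCC)OCC | intermediate
6 | diethyl [(2E,6Z)-7-iodo-3-methylocta-2,6-dien-1-yl]phosphonate | C/C(I)=C/CC/C(C)=C/CP(=O)(OCC)OCC | intermediate
7 | methyl (S)-2,2-dimethyl-1,3-dioxolane-4-carboxylate | COC(=O)[C@@H]1COC(C)(C)O1 | starting material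
8 | methyl (S)-2,3-dihydroxypropanoate | COC(=O)[C@@H](O)CO | intermediate
9 | methyl (S)-2-hydroxy-3-(triisopropylsilyloxy)propanoate | COC(=O)[C@@H](O)CO[Si](C(C)C)(C(C)C)C(C)C | intermediate
10 | methyl (S)-2-(tert-butyldiphenylsilyloxy)-3-(triisopropylsilyloxy)propanoate | COC(=O)[C@@H](O[Si](c1ccccc1)(c1ccccc1)C(C)(C)C)CO[Si](C(C)C)(C(C)C)C(C)C | intermediate
11 | (S)-2-(tert-butyldiphenylsilyloxy)-3-(triisopropylsilyloxy)propanal | O=C[C@@H](O[Si](c1ccccc1)(c1ccccc1)C(C)(C)C)CO[Si](C(C)C)(C(C)C)C(C)C | intermediate
12 | (2R,3E,5E,9Z)-2-(tert-butyldiphenylsilyloxy)-10-iodo-6-methyl-1-(triisopropylsilyloxy)undeca-3,5,9-triene (C8 R, O8 TBDPS, O9 TIPS) | CC(C)[Si](C(C)C)(C(C)C)OC[C@H](O[Si](c1ccccc1)(c1ccccc1)C(C)(C)C)/C=C/C=C(\C)CC/C=C(/C)I | intermediate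
13 | potassium methyl malonate (potassium 3-methoxy-3-oxopropanoate) | COC(=O)CC(=O)[O-].[K+] | starting material
14 | methyl (3S,4R,5S)-4-[(1R)-1-(tert-butyldiphenylsilyloxy)-2-(triisopropylsilyloxy)ethyl]-5-[(1E,5Z)-6-iodo-2-methylhepta-1,5-dien-1-yl]-2-oxooxolane-3-carboxylate (6S,7R,8R, C11 trans) | COC(=O)[C@H]1C(=O)O[C@@H](/C=C(\C)CC/C=C(/C)I)[C@@H]1[C@@H](O[Si](c2ccccc2)(c2ccccc2)C(C)(C)C)CO[Si](C(C)C)(C(C)C)C(C)C | intermediate
15 | dilithium 2-{(1R,2S,3E,7Z)-1-[(1R)-1-(tert-butyldiphenylsilyloxy)-2-(triisopropylsilyloxy)ethyl]-2-hydroxy-8-iodo-4-methylnona-3,7-dien-1-yl}propanedioate | [Li+].[Li+].[O-]C(=O)C(C(=O)[O-])[C@H]([C@@H](O)/C=C(\C)CC/C=C(/C)I)[C@@H](O[Si](c1ccccc1)(c1ccccc1)C(C)(C)C)CO[Si](C(C)C)(C(C)C)C(C)C | intermediate (not isolated)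
16 | (3S,4R,5S)-4-[(1R)-1-(tert-butyldiphenylsilyloxy)-2-(triisopropylsilyloxy)ethyl]-5-[(1E,5Z)-6-iodo-2-methylhepta-1,5-dien-1-yl]-2-oxooxolane-3-carboxylic acid | OC(=O)[C@H]1C(=O)O[C@@H](/C=C(\C)CC/C=C(/C)I)[C@@H]1[C@@H](O[Si](c2ccccc2)(c2ccccc2)C(C)(C)C)CO[Si](C(C)C)(C(C)C)C(C)C | intermediate
17 | (4R,5S)-3-[(diethylamino)methyl]-4-[(1R)-1-(tert-butyldiphenylsilyloxy)-2-(triisopropylsilyloxy)ethyl]-5-[(1E,5Z)-6-iodo-2-methylhepta-1,5-dien-1-yl]-2-oxooxolane-3-carboxylic acid (C3 of the ring, i.e. C11, as either epimer) | CCN(CC)CC1(C(=O)O)C(=O)O[C@@H](/C=C(\C)CC/C=C(/C)I)[C@@H]1[C@@H](O[Si](c2ccccc2)(c2ccccc2)C(C)(C)C)CO[Si](C(C)C)(C(C)C)C(C)C | intermediate (not isolated)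
18 | (4R,5S)-4-[(1R)-1-(tert-butyldiphenylsilyloxy)-2-(triisopropylsilyloxy)ethyl]-5-[(1E,5Z)-6-iodo-2-methylhepta-1,5-dien-1-yl]-3-methylideneoxolan-2-one | C=C1C(=O)O[C@@H](/C=C(\C)CC/C=C(/C)I)[C@@H]1[C@@H](O[Si](c2ccccc2)(c2ccccc2)C(C)(C)C)CO[Si](C(C)C)(C(C)C)C(C)C | intermediate
19 | (4R,5S)-4-[(1R)-1-(tert-butyldiphenylsilyloxy)-2-hydroxyethyl]-5-[(1E,5Z)-6-iodo-2-methylhepta-1,5-dien-1-yl]-3-methylideneoxolan-2-one | C=C1C(=O)O[C@@H](/C=C(\C)CC/C=C(/C)I)[C@@H]1[C@@H](O[Si](c2ccccc2)(c2ccccc2)C(C)(C)C)CO | intermediate
20 | (2R)-2-(tert-butyldiphenylsilyloxy)-2-{(2S,3R)-2-[(1E,5Z)-6-iodo-2-methylhepta-1,5-dien-1-yl]-4-methylidene-5-oxooxolan-3-yl}acetaldehyde | C=C1C(=O)O[C@@H](/C=C(\C)CC/C=C(/C)I)[C@@H]1[C@@H](O[Si](c2ccccc2)(c2ccccc2)C(C)(C)C)C=O | intermediate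
21 | (1(10)Z,4E,6S,7R,8R,9R)-8-(tert-butyldiphenylsilyloxy)-9-hydroxygermacra-1(10),4,11(13)-trien-12,6-olide | C=C1C(=O)O[C@H]2/C=C(\C)CC/C=C(/C)[C@@H](O)[C@H](O[Si](c3ccccc3)(c3ccccc3)C(C)(C)C)[C@H]12 | intermediate
22 | (1(10)Z,4E,6S,7R,8R,9R)-9-acetoxy-8-(tert-butyldiphenylsilyloxy)germacra-1(10),4,11(13)-trien-12,6-olide | C=C1C(=O)O[C@H]2/C=C(\C)CC/C=C(/C)[C@@H](OC(C)=O)[C@H](O[Si](c3ccccc3)(c3ccccc3)C(C)(C)C)[C@H]12 | intermediate
23 | (1(10)Z,4E,6S,7S,8R,9R)-9-acetoxy-8-hydroxygermacra-1(10),4,11(13)-trien-12,6-olide | C=C1C(=O)O[C@H]2/C=C(\C)CC/C=C(/C)[C@@H](OC(C)=O)[C@H](O)[C@H]12 | intermediate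
24 | angelic acid, (Z)-2-methylbut-2-enoic acid | C/C=C(/C)C(=O)O | starting material
25 | (Z)-2-methylbut-2-en-1-ol | C/C=C(/C)CO | intermediate
26 | [(2S,3R)-2,3-dimethyloxiran-2-yl]methanol | OC[C@]1(C)O[C@@H]1C | intermediate
27 | (2R,3R)-2,3-dimethyloxirane-2-carboxylic acid | OC(=O)[C@]1(C)O[C@@H]1C | intermediate
28 | (2R,3R)-2,3-dimethyloxirane-2-carboxylic 2,4,6-trichlorobenzoic anhydride | O=C(OC(=O)[C@]1(C)O[C@@H]1C)c2c(Cl)cc(Cl)cc2Cl | intermediate (not isolated)
29 | (1(10)Z,4E,6S,7R,8R,9R)-9-acetoxy-8-[(2R,3R)-2,3-dimethyloxirane-2-carbonyloxy]germacra-1(10),4,11(13)-trien-12,6-olide (CNP0304643.4) | C=C1C(=O)O[C@H]2/C=C(\C)CC/C=C(/C)[C@@H](OC(C)=O)[C@H](OC(=O)[C@]3(C)O[C@@H]3C)[C@H]12 | target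

## Step count and least certain steps

Total: 21 steps. Longest linear sequence: 14 steps (steps 1–4, 9–17 and 21 from geranyl bromide 1; the line from 7 through steps 5–9 is equally long).

**Step 10 (key step).** The most likely failures are insufficient facial discrimination at C7 and loss of material in oxidative side paths. The C6=C7 alkene is E-disubstituted, so allylic strain is weak and the two faces differ only by OSi against CH2OSi. After the radical addition, the allyl cation can be captured by acetate at C4 or lose a proton to a triene, the acidic C11–H of 14 can be oxidised again, and the malonyl radical can attack the iodoalkene. The fallback separates radical addition from ring closure. From 12, a visible-light atom-transfer addition of dimethyl bromomalonate (Ru(bpy)3Cl2, LiBr, DMF/H2O, room temperature) should give the 1,4-adduct allylic bromide F1 at lower temperature and without a stoichiometric metal oxidant. Warming F1 (NaHCO3, DMF, 80 °C) lets one ester carbonyl displace the allylic bromide at C6 with loss of bromomethane, which returns to the route at 14.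

**Step 15.** The most likely failure is the wrong facial selectivity at C9, because the configuration is decided by the conformation of the closing ten-membered ring and not by a simple acyclic model. Oligomerisation, if the closure is slow, is the second concern. The fallback corrects C9 after the ring is made. From 20, if the closure gives mainly the 9S alcohol F2, a Mitsunobu reaction of F2 with acetic acid (PPh3, diisopropyl azodicarboxylate, toluene, 0 °C) inverts C9 and installs the acetate in the same operation, which returns to the route at 22.

**Step 4.** The most likely failure is an unfavourable Z to E ratio with low conversion. The α-iodo ylide is thermally fragile, and incomplete iodination leaves the iodine-free ylide, which gives the iodine-free alkene. The fallback builds the haloalkene by cross-coupling. From 5, dibromo-olefination (CBr4, PPh3, CH2Cl2, 0 °C) gives the 1,1-dibromoalkene F3. A trans-selective Negishi monomethylation (ZnMe2, PdCl2(DPEphos), THF) replaces only the bromine trans to the chain and gives the (Z)-bromoalkene F4. Copper-catalysed halogen exchange (CuI, N,N′-dimethylethylenediamine, NaI, dioxane, 110 °C) proceeds with retention and returns to the route at 6.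

**Step 11.** The most likely failure is incomplete hydrolysis. Hydroxide first deprotonates the malonate-type C11–H, and the enolate shields both carbonyls; forcing the reaction starts to erode the silyl ethers. The fallback abandons the carboxyl handle. From 14, Krapcho demethoxycarbonylation (LiCl, wet DMSO, 130 °C) gives the unsubstituted lactone F5. Enolate aminomethylation (LiN(SiMe3)2, THF, −78 °C; dimethylmethylideneammonium iodide) gives the Mannich base F6. Quaternisation and elimination (MeI; then NaHCO3) return to the route at 18.

## Further compounds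

F1 | step 10 | dimethyl 2-{(2E,7Z)-1-[(1R)-1-(tert-butyldiphenylsilyloxy)-2-(triisopropylsilyloxy)ethyl]-4-bromo-8-iodo-4-methylnona-2,7-dien-1-yl}propanedioate (C7 and C8 arranged as in 14, C4 bromide as a mixture) | COC(=O)C(C(=O)OC)[C@H](/C=C/C(C)(Br)CC/C=C(/C)I)[C@@H](O[Si](c1ccccc1)(c1ccccc1)C(C)(C)C)CO[Si](C(C)C)(C(C)C)C(C)C
F2 | step 15 | (1(10)Z,4E,6S,7R,8R,9S)-8-(tert-butyldiphenylsilyloxy)-9-hydroxygermacra-1(10),4,11(13)-trien-12,6-olide | C=C1C(=O)O[C@H]2/C=C(\C)CC/C=C(/C)[C@H](O)[C@H](O[Si](c3ccccc3)(c3ccccc3)C(C)(C)C)[C@H]12
F3 | step 4 | diethyl [(2E)-7,7-dibromo-3-methylhepta-2,6-dien-1-yl]phosphonate | BrC(Br)=CCC/C(C)=C/CP(=O)(OCC)OCC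
F4 | step 4 | diethyl [(2E,6Z)-7-bromo-3-methylocta-2,6-dien-1-yl]phosphonate | C/C(Br)=C/CC/C(C)=C/CP(=O)(OCC)OCC
F5 | step 11 | (4R,5S)-4-[(1R)-1-(tert-butyldiphenylsilyloxy)-2-(triisopropylsilyloxy)ethyl]-5-[(1E,5Z)-6-iodo-2-methylhepta-1,5-dien-1-yl]oxolan-2-one | C1C(=O)O[C@@H](/C=C(\C)CC/C=C(/C)I)[C@@H]1[C@@H](O[Si](c2ccccc2)(c2ccccc2)C(C)(C)C)CO[Si](C(C)C)(C(C)C)C(C)C
F6 | step 11 | (4R,5S)-3-[(dimethylamino)methyl]-4-[(1R)-1-(tert-butyldiphenylsilyloxy)-2-(triisopropylsilyloxy)ethyl]-5-[(1E,5Z)-6-iodo-2-methylhepta-1,5-dien-1-yl]oxolan-2-one (C3 of the ring as either epimer) | CN(C)CC1C(=O)O[C@@H](/C=C(\C)CC/C=C(/C)I)[C@@H]1[C@@H](O[Si](c2ccccc2)(c2ccccc2)C(C)(C)C)CO[Si](C(C)C)(C(C)C)C(C)C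
A1 | alternative 1 | ten-membered trans-fused lactone with 8,9-acetonide and C11 methylene group (no C13) | C1C(=O)O[C@H]2/C=C(\C)CC/C=C(/C)[C@H]3OC(C)(C)O[C@@H]3[C@H]12
A2 | alternative 2 | ten-membered (1Z,4E)-dienone with C9 ketone, C8 4-methoxybenzyl ether and silylated C6 and C12 hydroxyls | O=C1/C(C)=C\CC/C(C)=C/[C@H](O[Si](C)(C)C(C)(C)C)[C@@H](C(=C)CO[Si](C)(C)C(C)(C)C)[C@H]1OCc2ccc(OC)cc2
A3 | alternative 3 | ten-membered lactone 8,9-diol (no C13) | C1C(=O)O[C@H]2/C=C(\C)CC/C=C(/C)[C@@H](O)[C@H](O)[C@H]12
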